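How much of the substrate stands as product or crystals after 50 s, and which change adds most?

substrate 0.049 M; salt in the second phase 0.0588 M; spent carrier 4.6 mM; time 50 s; volume of the second phase over the first 1.0

* product and crystals together at 50 s, in percent of the substrate charged
* the change that raises the amount of product and crystals together at 50 s, in percent of the substrate charged most ("none" if none brings more than 2 percentage points) (zeta / eta / theta / none)
* amount of product and crystals together at 50 s, in percent of the substrate charged, after theta

- zeta: doubling the solubility in step 4, all else as stated
- eta: doubling the amount of salt in the second phase, all else as stated
- theta: doubling the dissolution coefficient of step 4, all else as stated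

- amounts and yields of product count crystals too
- where a step has two of a species, its rate is k times that concentration squared, and two are used at each turn
- in the second phase: salt in the second phase, spent salt in the second phase; everything else is in the first
- charges count per volume of the first phase; a concentration in a rate is the amount of a species over the volume of its own phase; every rate counts per litre of the first phase
- given per volume of solution although it is solid: crystals
- run time (flask): 50 s

    spent carrier + salt in the second phase ⇌ fresh carrier + spent salt in the second phase (K1 = 21, k1 = 14 /M/s)
    substrate + fresh carrier → product + spent carrier (k2 = 11 /M/s)
    fresh carrier ⇌ dormant form (K3 = 1.6, k3 = 0.15 /s)
    crystals ⇌ product, rate k4*(cs4 - [product]) while solid is left; crystals form when [product] > cs4 (cs4 = 20 mM, k4 = 9.3 /s)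
    2 spent carrier ⇌ resting dimer, settled at all times (K5 = 250 /M)

Fresh carrier turns substrate into product and becomes spent carrier. Spent carrier takes salt from the second phase and becomes fresh again. Fresh carrier also balances with the dormant form. That balance relaxes with a half-life of 2.84 s, far shorter than the run, so the carrier can be treated as shared out among its forms. Substrate then falls pseudo-first-order, with a constant equal to 11 /M/s times the fresh part of the carrier charge.

Two versions of the flask can be solved in the head. If the salt step were instantly quick, no spent carrier would stand, fresh and dormant would split by 1.6, and the fresh share would be 38.5 %, giving 62.2 %. In the symmetric round, both steps pull equally, spent equals fresh, the share is 27.8 %, and the yield is 50.5 %.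

The pull of the flask, the salt step's constant times salt over the substrate step's constant times substrate, is 1.53 at the charges, above the even value of one, so the reckoning places the flask between the two, with spent carrier below fresh but not absent. This gives a working share of 30.7 %, the part of the charged carrier standing fresh, and a yield of 54.0 %. Resting dimer is left out of this reckoning, though its constant times the spent carrier charge is 1.1, so the yield should come out somewhat lower.

Doubling the salt doubles the pull and lifts the share to 34.2 %, worth 3.8 percentage points. Product stands on the left of no carrier step, and crystals count with it, so the reckoning stays at 54.0 % after theta. The choice is eta.

The forecast gave 54 %, eta and 54 %, holding that “doubling the salt pushes more carrier into the fresh form”. The simulation gives 52.4 %, eta and 52.4 % after theta. Eta gains 8.8 points, more than reckoned, while zeta gains 0 points and theta 0 points.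

The working share contains no carrier charge, so it carries over unchanged to the neighbouring flask with 0.0028 M of spent carrier. There the reckoning gives 37.7 %, and that flask's run gives 37.7 %. At 50.0 s, resting dimer holds 5.12 % of the carrier in the neighbour, less than the 8.10 % in the first flask. The neighbour ends with 62 % of its substrate still there and crystals at 0 %.

The rate constants were drawn at random within sensible limits; the rest is arithmetic.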